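- You asked me two things about each of two flasks: which form holds the most L at the end, and how much it holds.

| flask | L | temperature | remark | time |
|---|---|---|---|---|
| north-east | 0.047 M | 0 °C | run made earlier |  |
| west | 0.19 M | 15 °C | run made earlier |  |
| ash | 0.094 M | 5 °C |  | 40 h |
| birch | 0.094 M | 25 °C |  | 40 h |

| run | time / h | L / % | D / % | X / % |
|---|---|---|---|---|
| north-east | 4.00 | 87.0 | 7.0 | 0.9 |
| north-east | 8.00 | 77.1 | 12.9 | 2.0 |
| north-east | 12.0 | 68.2 | 17.1 | 2.8 |
| north-east | 15.0 | 63.1 | 20.6 | 3.3 |
| north-east | 20.0 | 56.3 | 25.0 | 4.5 |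
| north-east | 25.0 | 50.0 | 28.7 | 4.8 |
| west | 1.33 | 69.7 | 11.4 | 2.9 |
| west | 2.00 | 63.1 | 14.2 | 3.1 |
| west | 3.00 | 56.3 | 14.6 | 5.1 |
| west | 5.00 | 49.0 | 13.6 | 7.6 |
| west | 10.0 | 39.2 | 10.0 | 12.3 |
| west | 15.0 | 31.9 | 6.9 | 16.6 |

(standard deviation of a reading: 0.3 percentage points)

1. which of these there is most of at the end, counted by the L in it, ash (D / L / X)
2. which of these there is most of at the end, counted by the L in it, birch (D / L / X)
3. how much there is at the end of the one of these that leads, in percent of the L charged: ash
4. how much there is at the end of the one of these that leads, in percent of the L charged: birch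

- the earlier runs were read with a standard deviation of 0.3 percentage points
- a reading or a percentage of D counts all its forms, free or not
- a reading of L is of its free form alone

- In ash the close contest was D against free L, so I followed the lead ratio ρ: D with all its forms over free L, both in percent of the L charged. D stands ahead of L when ρ is above one.
- West's highest reading was 0.278 at 5.00 h, and I carried that west peak of the lead ratio.
- North-east read 0.574 at 25.0 h, still climbing from 0.444 at 20.0 h. Ash, at 5 °C, lay between those two temperatures, and to pass one it needed 3.60 times west's peak. I judged that it would stop short, leaving L first with D close behind.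
- West's L still led its X at 15.0 h, but the gap had narrowed from 27 percentage points at 10.0 h to 15 points. Birch was hotter than west and ran longer than west's last reading, so I judged that X would pass L there and put X first in birch.
- The forecast you sent gave D at 31% for ash, saying “D leads narrowly over L, which is a real uncertainty”, and X at 50% for birch. I agreed on birch and differed on ash.
- Ash gave L at 33.6% with D at 27.8%, so ρ was 0.827, below one. Birch gave X at 48.2%, with ρ at 0.0410.

    L ⇌ D (K = 0.510, k = 6.40 × 10⁻⁴ min⁻¹, Ea = 87.0 kJ mol⁻¹, ΔH = −88.0 kJ mol⁻¹)
    L ⇌ X (K = 7.00, k = 1.00 × 10⁻⁴ min⁻¹, Ea = 91.0 kJ mol⁻¹, ΔH = 5.00 kJ mol⁻¹)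
    2 L → J (k = 0.00160 L mol⁻¹ min⁻¹, Ea = 75.0 kJ mol⁻¹)
    L + D ⇌ Q, settled at all times (K = 15.0 L mol⁻¹, ΔH = −35.0 kJ mol⁻¹)
    (constants at 5 °C)

- Neither flask had come to rest at 40 h. At 400 h, ash held L 9.85%, D 5.96%, X 40.9% and J 42.5%, with ρ down to 0.605. Birch's ρ stayed at 0.0406, a pre-equilibrium, with L and free D relaxing in 0.0553 h. Meanwhile its X slid from 48.2% to 36.7% as J rose from 45.4% to 58.9%.
- A neighbour flask like birch but kept at 10 °C lies midway in temperature between ash and west. The geometric mean of their ratios gave ρ of 0.479, below one. The computed neighbour gave L 33% and D 12.6%, a ρ of 0.383, also below one but lower than my estimate.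

The readings were generated by integration for an exercise, noise included.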